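**Retrosynthetic overview**

1. Numbering used throughout: O1, C2 (aryl), C3 (methyl), O4, C4a, C5 (OMe), C6, C7 (side chain), C8, C8a. The (E)-allylic alcohol at C7 is traced back through the enoate (ester reduction) and the C7 aldehyde (Horner–Wadsworth–Emmons) to a C7 methyl ester.
2. The plan rests on C2: a single ArCH carbon lodged between O1 and C3 of the dioxane ring. Cutting C2–O1 and C2–C3 and rejoining O1 to C3 shrinks the ring to the five-membered acetal O1–C3H(CH3)–O4, a 2-methyl-1,3-benzodioxole, and leaves an aryl carbene.
3. Forward, the carbene from 3,4,5-trimethoxyphenyldiazomethane is inserted into the O1–C3 acetal bond by an oxonium ylide [1,2]-Stevens shift on a chiral dirhodium carboxylate. This one step forms C2–O1, C2–C3 and both stereocentres; the C7 ester steers the ylide to O1.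
4. Ring order: the dioxole ring is made first by acetalisation of methyl 3,4-dihydroxy-5-methoxybenzoate, and is then expanded to the dioxane ring. The diazo compound is released from the tosylhydrazone sodium salt of 3,4,5-trimethoxybenzaldehyde.

Key step: step 4

Assumption: the sense of asymmetric induction in the new ring expansion cannot be derived from precedent, so Rh2(PTTL)4 is defined as the enantiomer that is found to give the (2R,3R) product.

Step 1
Reactants: 1 methyl 3,4-dihydroxy-5-methoxybenzoate; 2 acetaldehyde diethyl acetal
Product: 3 methyl 7-methoxy-2-methyl-1,3-benzodioxole-5-carboxylate (racemic)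
Conditions: 2 (3 equiv), PPTS (5 mol%), toluene, reflux with distillative removal of EtOH; Et3N quench
Reagents that add atoms: none
Why: Acid-catalysed transacetalisation, in which the two phenols add in turn to the ethoxy oxocarbenium ion from 2 and removal of ethanol drives closure of the five-membered cyclic acetal; the acetal carbon forms racemic, which does not matter because it is planarised in step 4.

Step 2
Reactants: 4 3,4,5-trimethoxybenzaldehyde; 5 p-toluenesulfonyl hydrazide
Product: 6 3,4,5-trimethoxybenzaldehyde (E)-N-tosylhydrazone
Conditions: MeOH, rt; product collected by filtration and recrystallised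
Reagents that add atoms: none
Why: Condensation of the aldehyde with the sulfonyl hydrazide should give the crystalline (E)-tosylhydrazone.

Step 3
Reactants: 6 3,4,5-trimethoxybenzaldehyde (E)-N-tosylhydrazone
Product: 7 sodium salt of tosylhydrazone 6
Conditions: NaOMe (1.0 equiv), MeOH, rt; evaporation, drying in vacuo, storage in the dark
Reagents that add atoms: sodium methoxide, C[O-].[Na+]
Why: Deprotonation of the acidic sulfonamide N–H gives the Bamford–Stevens salt, isolated dry so that its later fragmentation is the only source of the diazo compound.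

Step 4
Reactants: 3 methyl 7-methoxy-2-methyl-1,3-benzodioxole-5-carboxylate (racemic); 7 sodium salt of tosylhydrazone 6
Product: 9 methyl (2R,3R)-5-methoxy-3-methyl-2-(3,4,5-trimethoxyphenyl)-2,3-dihydro-1,4-benzodioxine-7-carboxylate, via aryldiazomethane 8 (not isolated)
Conditions: 7 (1.0 equiv, added in portions over several hours), 3 (3 equiv, excess recovered), dirhodium tetrakis[N-phthaloyl-tert-leucinate] Rh2(PTTL)4 (2 mol%) as the single enantiomer that leads to (2R,3R)-9, BnEt3NCl (10 mol%), PhCF3, 40 °C, exclusion of light
Reagents that add atoms: none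
Why: Proposed new method: the electrophilic rhodium carbene formed from 8 on Rh2(PTTL)4 (divalent rhodium) should be captured by the acetal oxygen of 3 that becomes O1, and in the rhodium-associated oxonium ylide the O1–C(acetal) bond should break to a pair of an O4-stabilised oxocarbenium ion (or α-oxy radical) and a metal-bound benzylic carbon that recombine at carbon, a formal [1,2]-Stevens shift of the acetal carbon from O1 to the carbene carbon. The closest known reaction type is the rhodium- or copper-catalysed ring expansion of 1,3-dioxolanes and related cyclic acetals to 1,4-dioxanes by oxonium ylide [1,2]-shift with diazo esters and diazo ketones; new are the donor-only aryl carbene, the aryl acetal oxygen as nucleophile and the demand for enantiocontrol. The dioxane ring is closed by ring expansion, the C2–C3 bond forming in a 6-endo-trig recombination of the tethered benzylic carbon with the C3=O4 oxocarbenium carbon. Since C3 is planar in the ring-opened pair, both enantiomers of 3 should converge, and C2 and C3 are then set together in the recombination: the absolute sense by the chiral carboxylate wall around the rhodium-bound ylide, the trans relation by a half-chair transition state with aryl and methyl both pseudo-equatorial. The step needs ylide formation at O1 and not at O4, which the substrate secures because O4 is crowded by the C5 methoxy group and has its lone pair delocalised into the para ester, whereas O1 is meta to the ester and flanked only by C8–H; the unstabilised benzylic ylide is expected to rearrange faster than it reverts, so that this preference is carried into the product. Slow phase-transfer-limited release of 8, an excess of 3 and a non-coordinating solvent are meant to hold back azine and stilbene formation and to keep the ylide on the metal until it has rearranged.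

Step 5
Reactants: 9 methyl (2R,3R)-5-methoxy-3-methyl-2-(3,4,5-trimethoxyphenyl)-2,3-dihydro-1,4-benzodioxine-7-carboxylate
Product: 10 [(2R,3R)-5-methoxy-3-methyl-2-(3,4,5-trimethoxyphenyl)-2,3-dihydro-1,4-benzodioxin-7-yl]methanol
Conditions: i-Bu2AlH (2.5 equiv), CH2Cl2, –78 °C to 0 °C; aqueous potassium sodium tartrate work-up
Reagents that add atoms: none
Why: Hydride reduction of the aryl ester to the benzylic alcohol; C2 and C3 are ether carbons without an acidifying neighbour and are not touched.

Step 6
Reactants: 10 [(2R,3R)-5-methoxy-3-methyl-2-(3,4,5-trimethoxyphenyl)-2,3-dihydro-1,4-benzodioxin-7-yl]methanol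
Product: 11 (2R,3R)-5-methoxy-3-methyl-2-(3,4,5-trimethoxyphenyl)-2,3-dihydro-1,4-benzodioxine-7-carbaldehyde
Conditions: activated MnO2 (10 equiv), CH2Cl2, rt
Reagents that add atoms: none
Why: Chemoselective oxidation of the benzylic alcohol on MnO2 stops at the aldehyde and leaves the ethers and both stereocentres alone.

Step 7
Reactants: 11 (2R,3R)-5-methoxy-3-methyl-2-(3,4,5-trimethoxyphenyl)-2,3-dihydro-1,4-benzodioxine-7-carbaldehyde; 12 triethyl phosphonoacetate
Product: 13 ethyl (E)-3-[(2R,3R)-5-methoxy-3-methyl-2-(3,4,5-trimethoxyphenyl)-2,3-dihydro-1,4-benzodioxin-7-yl]prop-2-enoate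
Conditions: 12 (1.2 equiv), LiCl (1.2 equiv), DBU (1.1 equiv), MeCN, 0 °C to rt
Reagents that add atoms: none
Why: Horner–Wadsworth–Emmons olefination with the stabilised phosphonate anion should give the (E)-enoate through the favoured anti pathway, and the mild amine base does not endanger the C2–H centre.

Step 8
Reactants: 13 ethyl (E)-3-[(2R,3R)-5-methoxy-3-methyl-2-(3,4,5-trimethoxyphenyl)-2,3-dihydro-1,4-benzodioxin-7-yl]prop-2-enoate
Product: 14 (E)-3-[(2R,3R)-5-methoxy-3-methyl-2-(3,4,5-trimethoxyphenyl)-2,3-dihydro-1,4-benzodioxin-7-yl]prop-2-en-1-ol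
Conditions: i-Bu2AlH (2.5 equiv), CH2Cl2, –78 °C; aqueous potassium sodium tartrate work-up
Reagents that add atoms: none
Why: 1,2-Reduction of the α,β-unsaturated ester by the aluminium hydride at low temperature should give the (E)-allylic alcohol without touching the alkene or the stereocentres.

**Compound list**

1 | methyl 3,4-dihydroxy-5-methoxybenzoate | COC(=O)c1cc(O)c(O)c(OC)c1 | starting material
2 | acetaldehyde diethyl acetal (1,1-diethoxyethane) | CCOC(C)OCC | starting material
3 | methyl 7-methoxy-2-methyl-1,3-benzodioxole-5-carboxylate (racemic at the acetal carbon) | COC(=O)c1cc(OC)c2OC(C)Oc2c1 | intermediate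
4 | 3,4,5-trimethoxybenzaldehyde | COc1cc(C=O)cc(OC)c1OC | starting material
5 | p-toluenesulfonyl hydrazide | Cc1ccc(cc1)S(=O)(=O)NN | starting material
6 | 3,4,5-trimethoxybenzaldehyde (E)-N-tosylhydrazone | COc1cc(/C=N/NS(=O)(=O)c2ccc(C)cc2)cc(OC)c1OC | intermediate
7 | sodium salt of tosylhydrazone 6 | COc1cc(/C=N/[N-]S(=O)(=O)c2ccc(C)cc2)cc(OC)c1OC.[Na+] | intermediate
8 | 3,4,5-trimethoxyphenyldiazomethane (formed and consumed in step 4) | COc1cc(C=[N+]=[N-])cc(OC)c1OC | intermediate
9 | methyl (2R,3R)-5-methoxy-3-methyl-2-(3,4,5-trimethoxyphenyl)-2,3-dihydro-1,4-benzodioxine-7-carboxylate | COc1cc([C@H]2Oc3cc(C(=O)OC)cc(OC)c3O[C@@H]2C)cc(OC)c1OC | intermediate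
10 | [(2R,3R)-5-methoxy-3-methyl-2-(3,4,5-trimethoxyphenyl)-2,3-dihydro-1,4-benzodioxin-7-yl]methanol | COc1cc([C@H]2Oc3cc(CO)cc(OC)c3O[C@@H]2C)cc(OC)c1OC | intermediate
11 | (2R,3R)-5-methoxy-3-methyl-2-(3,4,5-trimethoxyphenyl)-2,3-dihydro-1,4-benzodioxine-7-carbaldehyde | COc1cc([C@H]2Oc3cc(C=O)cc(OC)c3O[C@@H]2C)cc(OC)c1OC | intermediate
12 | triethyl phosphonoacetate | CCOC(=O)CP(=O)(OCC)OCC | starting material
13 | ethyl (E)-3-[(2R,3R)-5-methoxy-3-methyl-2-(3,4,5-trimethoxyphenyl)-2,3-dihydro-1,4-benzodioxin-7-yl]prop-2-enoate | COc1cc([C@H]2Oc3cc(/C=C/C(=O)OCC)cc(OC)c3O[C@@H]2C)cc(OC)c1OC | intermediate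
14 | (E)-3-[(2R,3R)-5-methoxy-3-methyl-2-(3,4,5-trimethoxyphenyl)-2,3-dihydro-1,4-benzodioxin-7-yl]prop-2-en-1-ol | COc1cc([C@H]2Oc3cc(/C=C/CO)cc(OC)c3O[C@@H]2C)cc(OC)c1OC | target

Total step count: 8
Longest linear sequence: 7 steps (steps 2, 3, 4, 5, 6, 7, 8, from 3,4,5-trimethoxybenzaldehyde)

**Steps most likely to fail**

Step 4 (the new method). Three processes may defeat it. The carbene may be consumed by its own diazo precursor (azine and stilbene formation) faster than the weakly basic aryl acetal oxygen captures it. The ylide may rearrange after leaving the metal, or with memory of the acetal configuration, so that enantio- and diastereocontrol erode. Ylide formation at O4 would give the regioisomeric ring. The fallback uses known chemistry, sets out from 1 and returns to the route at 9; it takes C3 from the chiral pool and closes the ring by ionisation at C2. Ethyl (S)-lactate is silylated (TBSCl, imidazole, DMF) to ethyl (S)-2-[(tert-butyldimethylsilyl)oxy]propanoate F1. This is converted with MeNH(OMe)·HCl and i-PrMgCl into (S)-2-[(tert-butyldimethylsilyl)oxy]-N-methoxy-N-methylpropanamide F2. Addition of 3,4,5-trimethoxyphenylmagnesium bromide (THF, 0 °C) should give (S)-2-[(tert-butyldimethylsilyl)oxy]-1-(3,4,5-trimethoxyphenyl)propan-1-one F3, and HF·pyridine frees (S)-2-hydroxy-1-(3,4,5-trimethoxyphenyl)propan-1-one F4. Mitsunobu etherification of this alcohol with catechol 1 (PPh3, DIAD, THF, 0 °C) should engage the more acidic 4-OH para to the ester and proceed with inversion. The product is methyl 3-hydroxy-5-methoxy-4-{[(2R)-1-oxo-1-(3,4,5-trimethoxyphenyl)propan-2-yl]oxy}benzoate F5, which is expected to rest largely as its cyclic hemiketal and so be guarded against enolisation. NaBH4 (MeOH, 0 °C) reduces the ketone to methyl 3-hydroxy-4-{[(2R)-1-hydroxy-1-(3,4,5-trimethoxyphenyl)propan-2-yl]oxy}-5-methoxybenzoate F6 (both epimers at the carbinol carbon serve). BF3·OEt2 (CH2Cl2, 0 °C) then ionises the benzylic alcohol to the para-methoxy-stabilised cation, which the free 3-OH (the future O1) should close to the more stable trans ring, giving 9.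

Step 1. Ring closure of the electron-poor catechol may stall at the open mixed acetal under equilibrium control, while the acetaldehyde equivalent is lost to acid-promoted self-condensation. The fallback runs from 1 back to 3 through a higher oxidation level. Compound 1 and triethyl orthoacetate (cat. PPTS, toluene, EtOH distilled off) should give the cyclic orthoester methyl 2-ethoxy-7-methoxy-2-methyl-1,3-benzodioxole-5-carboxylate F7, a closure that is strongly favoured for catechols. Ionic hydrogenation (Et3SiH, BF3·OEt2, CH2Cl2, –78 °C) then replaces the ethoxy group by hydride through the 2-methyl-1,3-benzodioxolium ion and delivers 3; the ester is inert to the silane.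

Step 3. A salt that retains methanol or water, or has seen light, may fragment unevenly, so that release of the diazo compound is not matched to its consumption in step 4 and carbene dimerisation takes over. The fallback runs from 4 and rejoins the route at 8, generating the diazo compound by dehydrogenation instead of sulfinate elimination. Aldehyde 4 and excess hydrazine hydrate (EtOH, rt) give 3,4,5-trimethoxybenzaldehyde hydrazone F8. Oxidation with activated MnO2 over MgSO4 in PhCF3 at 0 °C and cold filtration should give a solution of 8. This is fed by syringe pump into 3 and the rhodium catalyst under the conditions of step 4, without the phase-transfer salt.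

**Further compounds**

F1 | step 4 | ethyl (S)-2-[(tert-butyldimethylsilyl)oxy]propanoate | CCOC(=O)[C@H](C)O[Si](C)(C)C(C)(C)C
F2 | step 4 | (S)-2-[(tert-butyldimethylsilyl)oxy]-N-methoxy-N-methylpropanamide | CON(C)C(=O)[C@H](C)O[Si](C)(C)C(C)(C)C
F3 | step 4 | (S)-2-[(tert-butyldimethylsilyl)oxy]-1-(3,4,5-trimethoxyphenyl)propan-1-one | COc1cc(cc(OC)c1OC)C(=O)[C@H](C)O[Si](C)(C)C(C)(C)C
F4 | step 4 | (S)-2-hydroxy-1-(3,4,5-trimethoxyphenyl)propan-1-one | COc1cc(cc(OC)c1OC)C(=O)[C@H](C)O
F5 | step 4 | methyl 3-hydroxy-5-methoxy-4-{[(2R)-1-oxo-1-(3,4,5-trimethoxyphenyl)propan-2-yl]oxy}benzoate | COc1cc(cc(OC)c1OC)C(=O)[C@@H](C)Oc1c(O)cc(cc1OC)C(=O)OC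
F6 | step 4 | methyl 3-hydroxy-4-{[(2R)-1-hydroxy-1-(3,4,5-trimethoxyphenyl)propan-2-yl]oxy}-5-methoxybenzoate | COc1cc(cc(OC)c1OC)C(O)[C@@H](C)Oc1c(O)cc(cc1OC)C(=O)OC
F7 | step 1 | methyl 2-ethoxy-7-methoxy-2-methyl-1,3-benzodioxole-5-carboxylate | CCOC1(C)Oc2cc(cc(OC)c2O1)C(=O)OC
F8 | step 3 | 3,4,5-trimethoxybenzaldehyde hydrazone | COc1cc(/C=N/N)cc(OC)c1OC
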